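Decide what to do with this flask at 8.0 d by counting partner before you think about any rate.

- east: substrate 0.10 M; partner 0.090 M; protic impurity 0.020 M; catalyst 72 µM; temperature 25 °C; the very flask that is asked about, followed so far
- flask: substrate 0.10 M; partner 0.0900 M; protic impurity 0.0200 M; catalyst 72 µM; temperature 25 °C; time 8.0 d

east run (percent of the substrate charged): time / h: target / % = 10.0: 28.4; 20.0: 52.9; 50.0: 68.3; 120: 71.2

(scatter of a reading: 1 percentage point)

- green: at 8.0 d raise the temperature by 10 K, then wait 8.0 d
- amber: change nothing and wait 8.0 d more
- violet: at 8.0 d take out 90% of the target then present, then wait 8.0 d
- ochre: at 8.0 d add catalyst, 50.0% of the amount charged, then wait 8.0 d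
- grey: at 8.0 d add partner, 100% of the amount charged, then wait 8.0 d

- target, in percent of the substrate first charged, at 8.0 d
- the option that brings most further target ("none" if no option brings more than 2 percentage points) (green / amber / violet / ochre / grey / none)
- target present, with what was taken out counted in, in percent of the substrate first charged, after violet
- target present, with what was taken out counted in, in percent of the substrate first charged, after grey

- removed target is counted in
- the earlier runs do not show what temperature does; that part of a forecast is a guess
- additions bring no volume worth counting

Take the even charge, one partner for each substrate, as the zero of your scale. Then suppose that each protic impurity spoils one partner, and let c_A, c_B and c_H be the starting concentrations of substrate, partner and protic impurity. The usable-partner ceiling U, the target that the partner left over can carry, in percent of the substrate charged, is then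

U = (c_B − c_H) / c_A = 70.0%

An even charge free of protic impurity has U at 100%, so this flask starts 30 percentage points short. Without the subtraction, partner allows 90.0%, and the reading of 71.2% at 120 h lies 19 points below that, with a scatter of 1 point. It lies 1.2 points above U, so I take partner as the limiting reagent and commit to U for the target at 8.0 d.

But that reading also equals 989 turnovers of the catalyst, and from these readings I cannot tell a catalyst that stops there from a count of partner. That is the risk in my choice.

Green, amber, violet and ochre add no partner, so I expect U to stand after each of them, with what is taken out counted in. The temperature part of this is a guess. Grey adds 0.0900 M against a shortfall of 0.0300 M, which lifts the count to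

U' = (c_B + added partner − c_H) / c_A = 160%

This is more than the substrate can fill, so after grey I expect the whole charge, 100%, as target. I choose grey.

The forecast says “The arithmetic points to partner running out” and gives 70.5% now and 70.7% after violet, where my reckoning has 70.0%, grey as the choice, as I do, and 98% after grey, where my reckoning has 100%.

The flask gives 70.1% now and 70.1% after violet. Choosing grey adds 30 points and reaches 100%, more than the 0 points of each other option.

    substrate + catalyst → catalyst + intermediate (k = 20.0 /M/min, Ea = 64.0 kJ/mol)
    partner + protic impurity → quenched reagent (k = 0.0890 /M/min, Ea = 51.0 kJ/mol)
    partner + catalyst + intermediate → catalyst + target (k = 650 /M²/min, Ea = 41.0 kJ/mol)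
    (constants at 25 °C)

Two steps draw on partner: at 8.04 h the target step takes it 11 times as fast as the quench path, yet at 19.2 h the flask has less of its protic impurity left, 0.950% of its charge, than of its partner, 20.9%, and at 96.0 h it holds 0.0199 M of quenched reagent, with 0% of partner left at 192 h. On this flask U of 70.0% stands beside 70.1% of target, with 29.9% as intermediate, and for the neighbour charged with 0.17 M of substrate the same count, 41.2%, stands beside its 41.5% of target.

(The numbers in the tables are simulated with constants of no real substance; noise was put on by code.)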